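**Retrosynthetic overview**

1. Feature: the target is one six-membered carbocycle with no stereocentre, C1(=O)–C2H=C3(n-C19H39)–C4H2–C5H2–C6H2. Its enone is the hydrolysis product of a 1-silyloxycyclohexa-1,3-diene, and cutting the ring bond C5–C6 of that diene unfolds C6–C1–C2–C3–C4–C5 into an acyclic (3Z)-2-silyloxy-4-nonadecylhexa-1,3,5-triene.
2. Ring formation (the only ring): thermal disrotatory 6π closure of triene 14 to silyl dienol ether 15, then acid hydrolysis to enone 16.
3. Triene 14 comes from kinetic enolisation and O-silylation of (Z)-dienone 11, which comes from Weinreb amide 9 and (Z)-dienoate 8.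
4. Dienoate 8 comes from stereoretentive Suzuki–Miyaura vinylation of (Z)-enol triflate 6, made from β-keto ester 4, itself the γ-alkylation product of the ethyl acetoacetate dianion with 1-bromooctadecane.

Key step: step 7

Remark: the target is achiral, so the only stereochemical element to control is the Z geometry of the C3=C4 alkene of triene 14; the in-flask adduct 10 carries a stereocentre and forms as a racemate.

**Step 1**
Reactants: 1 ethyl acetoacetate; 2 1-bromooctadecane
Product: 4 ethyl 3-oxodocosanoate, via acetoacetate dianion 3 (not isolated)
Conditions: NaH, THF, 0 °C; n-BuLi, 0 °C; then 2, 0 °C → rt; 1 M aq. HCl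
Reagents that add atoms: none
Why: Dianion γ-alkylation of a β-keto ester: the terminal carbanion of the sodium lithium dianion is the more nucleophilic site and should displace the primary bromide by SN2, while the stabilised C2 enolate stays untouched until the acidic quench.

**Step 2**
Reactants: 4 ethyl 3-oxodocosanoate
Product: 6 ethyl (2Z)-3-{[(trifluoromethyl)sulfonyl]oxy}docos-2-enoate, via lithium Z-enolate 5 (not isolated)
Conditions: Tf2O, aq. LiOH, toluene, 5 °C
Reagents that add atoms: trifluoromethanesulfonic anhydride, O=S(=O)(OS(=O)(=O)C(F)(F)F)C(F)(F)F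
Why: O-sulfonylation of a β-keto ester enolate: lithium holds the enolate oxygen and the ester carbonyl in a six-membered chelate, so triflation of this U-shaped enolate should place the triflyloxy group cis to the ester, which is the Z enol triflate.

**Step 3**
Reactants: 6 ethyl (2Z)-3-{[(trifluoromethyl)sulfonyl]oxy}docos-2-enoate; 7 potassium vinyltrifluoroborate
Product: 8 ethyl (2Z)-3-ethenyldocos-2-enoate
Conditions: PdCl2(dppf)·CH2Cl2 (cat.), Cs2CO3, THF/H2O, 65 °C
Reagents that add atoms: none
Why: Suzuki–Miyaura coupling: oxidative addition of the alkenyl C–O bond to zerovalent palladium (formed from the divalent palladium precatalyst), transmetallation of the vinyl group and reductive elimination all proceed with retention at the alkenyl carbon, so the vinyl group should end up cis to the ester.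

**Step 4**
Reactants: 8 ethyl (2Z)-3-ethenyldocos-2-enoate
Product: 9 (2Z)-3-ethenyl-N-methoxy-N-methyldocos-2-enamide
Conditions: MeNHOMe·HCl, i-PrMgCl, THF, −20 → 0 °C; dilute aq. HCl
Reagents that add atoms: N,O-dimethylhydroxylamine hydrochloride, CNOC.Cl
Why: Weinreb amide formation by aminolysis of the ester with the chloromagnesium amide made in the flask; the β,β-disubstituted acceptor resists conjugate addition and the cold conditions should leave the alkene geometry untouched.

**Step 5**
Reactants: 9 (2Z)-3-ethenyl-N-methoxy-N-methyldocos-2-enamide
Product: 11 (3Z)-4-ethenyltricos-3-en-2-one, via magnesium hemiaminal chelate 10 (not isolated)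
Conditions: MeMgBr, THF, −78 → 0 °C; aq. NH4Cl, 0 °C
Reagents that add atoms: methylmagnesium bromide, C[Mg]Br
Why: Weinreb ketone synthesis: the five-membered magnesium chelate of the tetrahedral adduct survives until the neutral quench, so a single methyl group is delivered and the cis-dienone is released only under cold, non-isomerising conditions.

**Step 6**
Reactants: 11 (3Z)-4-ethenyltricos-3-en-2-one; 12 tert-butyldimethylsilyl chloride
Product: 14 tert-butyl{[(3Z)-4-ethenyltricosa-1,3-dien-2-yl]oxy}dimethylsilane, via lithium trienolate 13 (not isolated)
Conditions: LiN(i-Pr)2, THF, −78 °C; then 12, DMPU, −78 → 0 °C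
Reagents that add atoms: none
Why: Kinetic enolisation of a β,β-disubstituted enone with a hindered lithium amide removes a proton from the α′-methyl group and not from the γ-CH2 of the chain, and O-silylation of the cross-conjugated lithium enolate (activated by DMPU) should give the 2-silyloxy triene with the central Z alkene unchanged.

**Step 7**
Reactants: 14 tert-butyl{[(3Z)-4-ethenyltricosa-1,3-dien-2-yl]oxy}dimethylsilane
Product: 15 tert-butyldimethyl[(3-nonadecylcyclohexa-1,3-dien-1-yl)oxy]silane
Conditions: toluene (degassed, 0.02 M), BHT (cat.), sealed tube, 120 °C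
Reagents that add atoms: none
Why: Thermal six-electron electrocyclisation: in its s-cis,Z,s-cis conformer the triene should pass through a boat-like transition state in which the two terminal CH2 carbons (C1 and C6 of the triene) rotate in a disrotatory sense and form the ring bond C5–C6 of the carbocycle, as orbital symmetry requires for a thermal 6π process. The closest known reaction type is the thermal closure of (Z)-hexa-1,3,5-trienes to cyclohexa-1,3-dienes, which is established for 2-silyloxy trienes derived from cis-dienones. The single ring is thus closed by a 6π disrotatory carbon–carbon bond formation, and no stereocentre arises because both termini are unsubstituted CH2 groups. The step needs the central alkene to be Z and the enol ether double bond to sit at the terminal carbon; the first is fixed by the chelation-controlled triflation and the stereoretentive coupling, the second by kinetic enolisation of the methyl group. Because the nonadecyl chain lies trans to the silyloxyvinyl arm, no allylic hydrogen is placed for a competing 1,5-hydrogen shift, and the silyl dienol ether formed carries oxygen at C1 and the chain at C3 of the ring as the hydrolysis requires. High dilution and a radical inhibitor should hold back intermolecular cycloaddition and polymerisation of the electron-rich diene.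

**Step 8**
Reactants: 15 tert-butyldimethyl[(3-nonadecylcyclohexa-1,3-dien-1-yl)oxy]silane
Product: 16 3-nonadecylcyclohex-2-en-1-one
Conditions: 1 M aq. HCl, THF, rt
Reagents that add atoms: none
Why: Acid hydrolysis of a silyl dienol ether: protonation at the diene terminus C4 and loss of the silyl group to water should leave the C1 carbonyl conjugated with C2=C3, and any deconjugated isomer from protonation at C2 would be brought into conjugation by the same acid.

**Compound list**

1 | ethyl acetoacetate | CCOC(=O)CC(C)=O | starting material
2 | 1-bromooctadecane | CCCCCCCCCCCCCCCCCCBr | starting material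
3 | sodium lithium dianion of ethyl acetoacetate | [Na+].[Li+].[CH2-]C(=O)[CH-]C(=O)OCC | intermediate (not isolated)
4 | ethyl 3-oxodocosanoate | CCOC(=O)CC(=O)CCCCCCCCCCCCCCCCCCC | intermediate
5 | lithium (2Z)-1-ethoxy-1-oxodocos-2-en-3-olate | [Li+].CCOC(=O)/C=C(\[O-])CCCCCCCCCCCCCCCCCCC | intermediate (not isolated)
6 | ethyl (2Z)-3-{[(trifluoromethyl)sulfonyl]oxy}docos-2-enoate | CCOC(=O)/C=C(\OS(=O)(=O)C(F)(F)F)CCCCCCCCCCCCCCCCCCC | intermediate
7 | potassium vinyltrifluoroborate | [K+].C=C[B-](F)(F)F | starting material
8 | ethyl (2Z)-3-ethenyldocos-2-enoate | CCOC(=O)/C=C(\C=C)CCCCCCCCCCCCCCCCCCC | intermediate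
9 | (2Z)-3-ethenyl-N-methoxy-N-methyldocos-2-enamide | CON(C)C(=O)/C=C(\C=C)CCCCCCCCCCCCCCCCCCC | intermediate
10 | bromomagnesium (3Z)-4-ethenyl-2-[methoxy(methyl)amino]tricos-3-en-2-olate (racemic) | CON(C)C(C)(O[Mg]Br)/C=C(\C=C)CCCCCCCCCCCCCCCCCCC | intermediate (not isolated)
11 | (3Z)-4-ethenyltricos-3-en-2-one | CC(=O)/C=C(\C=C)CCCCCCCCCCCCCCCCCCC | intermediate
12 | tert-butyldimethylsilyl chloride | CC(C)(C)[Si](C)(C)Cl | starting material
13 | lithium (3Z)-4-ethenyltricosa-1,3-dien-2-olate | [Li+].C=C([O-])/C=C(\C=C)CCCCCCCCCCCCCCCCCCC | intermediate (not isolated)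
14 | tert-butyl{[(3Z)-4-ethenyltricosa-1,3-dien-2-yl]oxy}dimethylsilane | C=C(O[Si](C)(C)C(C)(C)C)/C=C(\C=C)CCCCCCCCCCCCCCCCCCC | intermediate
15 | tert-butyldimethyl[(3-nonadecylcyclohexa-1,3-dien-1-yl)oxy]silane | CC(C)(C)[Si](C)(C)OC1=CC(CCCCCCCCCCCCCCCCCCC)=CCC1 | intermediate
16 | 3-nonadecylcyclohex-2-en-1-one | CCCCCCCCCCCCCCCCCCCC1=CC(=O)CCC1 | target

**Totals**

Total step count: 8. Longest linear sequence: 8 steps (from ethyl acetoacetate).

**Steps most likely to fail**

Step 7. The closure may be too slow at temperatures the silyl trienol ether tolerates, so that intermolecular cycloaddition, polymerisation or adventitious desilylation overtakes ring formation. The fallback builds the ring by a Robinson-type annulation instead; it sets out from 4 and rejoins the route at 16.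
- Base-catalysed Michael addition of 4 to but-3-en-2-one (cat. NaOEt, EtOH, 0 °C) should give ethyl 3-oxo-2-(3-oxobutyl)docosanoate F1 (racemic).
- Intramolecular aldol condensation of the methyl ketone onto the C3 ketone (pyrrolidine, AcOH, toluene, reflux) should give ethyl 2-nonadecyl-4-oxocyclohex-2-ene-1-carboxylate F2 (racemic).
- Saponification with KOH in aqueous ethanol at reflux, then acidification, should decarboxylate the vinylogous β-keto acid and deliver 16.

Step 6. Deprotonation may stray to the γ-CH2 of the chain, O-silylation may be incomplete at low temperature, and the silyl trienol ether may lose its silyl group or its alkene geometry during isolation. The fallback makes the trienol ether by carbonyl methylenation, without going through the dienone; it sets out from 8 and rejoins the route at 16.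
- Methylenation of the ester carbonyl of 8 with Cp2Ti(μ-Cl)(μ-CH2)AlMe2 (pyridine, THF/toluene, −40 °C → rt) should give (3Z)-4-ethenyl-2-ethoxytricosa-1,3-diene F3.
- The same thermal 6π closure (toluene, 120 °C) should convert F3 into 1-ethoxy-3-nonadecylcyclohexa-1,3-diene F4.
- Hydrolysis of F4 with 1 M aq. HCl in THF should give 16.

Step 2. Control of enolate geometry may erode during triflation, giving a mixture of geometrical isomers of which only the Z form leads to a triene that can close. The fallback sets the geometry by anti-hydroiodination of an alkynoate; it sets out from 6 (as the isomer mixture) and rejoins the route at 8.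
- Elimination of triflic acid with LiN(SiMe3)2 (THF, −78 °C → rt) should converge both isomers on ethyl docos-2-ynoate F5.
- Hydroiodination with NaI in AcOH at about 110 °C should give ethyl (2Z)-3-iododocos-2-enoate F6.
- Suzuki–Miyaura coupling of F6 with 7 under the conditions of step 3 should give 8 with retention of geometry.

**Further compounds**

F1 | step 7 | ethyl 3-oxo-2-(3-oxobutyl)docosanoate (racemic) | CCOC(=O)C(CCC(C)=O)C(=O)CCCCCCCCCCCCCCCCCCC
F2 | step 7 | ethyl 2-nonadecyl-4-oxocyclohex-2-ene-1-carboxylate (racemic) | CCOC(=O)C1CCC(=O)C=C1CCCCCCCCCCCCCCCCCCC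
F3 | step 6 | (3Z)-4-ethenyl-2-ethoxytricosa-1,3-diene | C=C(OCC)/C=C(\C=C)CCCCCCCCCCCCCCCCCCC
F4 | step 6 | 1-ethoxy-3-nonadecylcyclohexa-1,3-diene | CCOC1=CC(CCCCCCCCCCCCCCCCCCC)=CCC1
F5 | step 2 | ethyl docos-2-ynoate | CCOC(=O)C#CCCCCCCCCCCCCCCCCCCC
F6 | step 2 | ethyl (2Z)-3-iododocos-2-enoate | CCOC(=O)/C=C(\I)CCCCCCCCCCCCCCCCCCC
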